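**Plan**

1. Retrosynthesis: cut C12–C13 (diene from a C12 iodide and the Grignard reagent of chloroprene), then C8–C9 (ring B, from a C8 methyl ketone and a C9=C11 enoate), then C9=C11 (olefination of a C9 aldehyde). The remaining ring A fragment is traced to dehydroabietic acid by excising its aromatic ring C.
2. Enabling feature: C4 and C10 of ring A each carry an axial methyl and flank C5–H, so the triad C4/C5/C10 is almost meso. Ring A of natural dehydroabietic acid therefore serves as ring A of this ent-labdane when its C4 is read as C10 (carboxyl carbon becomes C9) and its C10 as C4 (aryl carbon C9 becomes C18). The C8 tertiary carbinol next to C9, which carries the C11–C12 arm, is the retron of a ketone/enoate reductive coupling.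
3. Forward order: the C6 oxygen is set on the intact tricycle and ring C is degraded to two carboxyls. The three carboxyl carbons are then differentiated into C8 methyl ketone, C18 silyloxymethyl and C9 enoate, ring B is closed in the key step, and the diene unit is joined last at C12.
4. Stereochemistry: C4, C5 and C10 come from the pool. C6 comes from hydride delivery to the 6-ketone on the face away from the two axial methyls; the alcohol is axial on the tricycle and equatorial once ring B is rebuilt on the other flank. C8 and C9 come from the chair transition state of the key step.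

Key step: step 16

Remark: the tricyclic compounds carry abietane numbers; the ring A fragments and all later compounds carry the labdane numbers of the target (old C4 = C10, old C10 = C4, old C18 = C9, old C9 = C18). Ring A keeps the configuration of 1 throughout (both ring methyls axial and cis, H5 trans to them). Two carbinol centres that are removed later (C7 after step 3, C8 after step 11) are carried as epimer mixtures.

Step 1
Reactants: 1 dehydroabietic acid
Product: 2 methyl dehydroabietate (methyl abieta-8,11,13-trien-18-oate)
Conditions: MeI, K2CO3, DMF, rt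
Reagents that add atoms: iodomethane, CI
Why: O-alkylation of the carboxylate (SN2 esterification) avoids attack at the hindered neopentyl carbonyl carbon and makes the C18 carboxyl inert to the oxidations that follow.

Step 2
Reactants: 2 methyl dehydroabietate
Product: 3 methyl 7-oxodehydroabietate (methyl 7-oxoabieta-8,11,13-trien-18-oate)
Conditions: CrO3, AcOH/Ac2O, rt
Reagents that add atoms: chromium trioxide, O=[Cr](=O)=O
Why: Benzylic oxidation with CrO3 in acetic acid, routine for dehydroabietates, should convert the ring B benzylic methylene C7 into the aryl ketone.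

Step 3
Reactants: 3 methyl 7-oxodehydroabietate
Product: 4 methyl 7-hydroxydehydroabietate (C7 epimer mixture)
Conditions: NaBH4, MeOH/THF, 0 °C
Reagents that add atoms: none
Why: Borohydride reduction of the aryl ketone should give the benzylic alcohol without touching the hindered ester, and the C7 configuration is irrelevant because step 4 removes this centre.

Step 4
Reactants: 4 methyl 7-hydroxydehydroabietate
Product: 5 methyl abieta-6,8,11,13-tetraen-18-oate
Conditions: p-TsOH·H2O (cat.), toluene, reflux, Dean–Stark
Reagents that add atoms: none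
Why: Acid-catalysed E1 dehydration through the benzylic C7 cation can only lose H6 and should therefore give the styrene-type 6,7-alkene.

Step 5
Reactants: 5 methyl abieta-6,8,11,13-tetraen-18-oate
Product: 7 methyl 6-oxoabieta-8,11,13-trien-18-oate, via epoxide 6 (not isolated)
Conditions: mCPBA, CH2Cl2, 0 °C; then BF3·OEt2 (cat.), 0 °C
Reagents that add atoms: meta-chloroperbenzoic acid, OOC(=O)c1cccc(Cl)c1
Why: Prilezhaev epoxidation followed by Meinwald rearrangement, in which the Lewis acid opens the epoxide at benzylic C7 and a 1,2-hydride shift from C6 places the carbonyl at C6, so the facial course of the epoxidation has no consequence.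

Step 6
Reactants: 7 methyl 6-oxoabieta-8,11,13-trien-18-oate
Product: 8 methyl 6β-hydroxyabieta-8,11,13-trien-18-oate ((6R), axial hydroxyl on the intact six-membered ring B, cis to both axial methyls)
Conditions: NaBH4, MeOH, 0 °C
Reagents that add atoms: none
Why: In this ketone hydride reduction the β face of C6 is screened by the axial methyls on C4 and C10, so hydride should enter from the α face and set C6 as the axial 6β-alcohol (substrate control), the carbon skeleton staying unchanged.

Step 7
Reactants: 8 methyl 6β-hydroxyabieta-8,11,13-trien-18-oate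
Product: 9 methyl 6β-(tert-butyldimethylsilyloxy)abieta-8,11,13-trien-18-oate
Conditions: TBSOTf, 2,6-lutidine, CH2Cl2, 0 °C → rt
Reagents that add atoms: tert-butyldimethylsilyl triflate, CC(C)(C)[Si](C)(C)OS(=O)(=O)C(F)(F)F
Why: Silylation with a silyl triflate is the standard way to protect a hindered axial secondary alcohol, and the silyl ether tolerates the oxidative ring degradation.

Step 8
Reactants: 9 methyl 6β-(tert-butyldimethylsilyloxy)abieta-8,11,13-trien-18-oate
Product: 10 ring A diacid, 2-[(1R)-2-carboxy-1-(tert-butyldimethylsilyloxy)ethyl]-3-(methoxycarbonyl)-1,3-dimethylcyclohexane-1-carboxylic acid (C9 methyl ester on C10, C18 acid on C4, C8 acid on C7, C6 OTBS)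
Conditions: RuCl3·3H2O (cat.), NaIO4 (excess), CCl4/MeCN/H2O, rt
Reagents that add atoms: sodium periodate, [Na+].[O-]I(=O)(=O)=O; water, O
Why: RuO4 generated catalytically from RuCl3 and NaIO4 degrades the electron-rich trialkylbenzene ring (oxidative arene cleavage to carboxylic acids), leaving the aryl carbons C8 and C9 as carboxyls on the C7 methylene and on the quaternary ring carbon, while ester, silyl ether and the saturated ring A should survive.

Step 9
Reactants: 10 ring A diacid
Product: 11 Weinreb amide acid (C8 N-methoxy-N-methylamide, C18 acid, C9 methyl ester, C6 OTBS)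
Conditions: EDCI·HCl (1.1 equiv), HOBt, MeNHOMe·HCl, i-Pr2NEt, CH2Cl2, 0 °C → rt
Reagents that add atoms: N,O-dimethylhydroxylamine hydrochloride, CNOC.Cl
Why: Carbodiimide amidation discriminates on steric grounds, so the unhindered C7–CO2H should be activated and aminolysed while the carboxyl on the quaternary C4 stays free.

Step 10
Reactants: 11 Weinreb amide acid
Product: 12 keto acid (C8 methyl ketone, C18 acid, C9 methyl ester, C6 OTBS)
Conditions: MeMgBr (3.5 equiv), THF, −40 → 0 °C; aq. NH4Cl
Reagents that add atoms: methylmagnesium bromide, C[Mg]Br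
Why: Weinreb ketone synthesis, in which the chelated tetrahedral adduct prevents over-addition and releases the β-silyloxy ketone only on work-up, the C18 acid is masked as its magnesium carboxylate and the neopentyl methyl ester is too hindered to react at this temperature.

Step 11
Reactants: 12 keto acid
Product: 13 diol ester (C18 CH2OH, C8 secondary alcohol as epimer mixture, C9 methyl ester, C6 OTBS)
Conditions: BH3·THF (excess), THF, 0 °C → rt; MeOH quench
Reagents that add atoms: none
Why: Chemoselective borane reduction takes carboxylic acids and ketones but not esters, which tells the two neopentyl carboxyl carbons C18 and C9 apart; the C8 carbinol forms as an epimer mixture that step 14 removes.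

Step 12
Reactants: 13 diol ester
Product: 14 C18 tert-butyldiphenylsilyl ether (C8 secondary alcohol free, epimer mixture)
Conditions: TBDPSCl (1.05 equiv), imidazole, CH2Cl2, 0 °C → rt
Reagents that add atoms: tert-butyl(chloro)diphenylsilane, CC(C)(C)[Si](Cl)(c1ccccc1)c1ccccc1
Why: Sterically controlled silyl ether formation with the bulky chlorosilane should take the primary hydroxyl and leave the secondary one.

Step 13
Reactants: 14 C18 silyl ether
Product: 15 diol (C9 CH2OH on C10, C8 secondary alcohol as epimer mixture)
Conditions: LiAlH4, THF, 0 °C → rt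
Reagents that add atoms: none
Why: Hydride reduction with LiAlH4 converts even the hindered neopentyl methyl ester into the primary alcohol and leaves both silyl ethers intact.

Step 14
Reactants: 15 diol
Product: 16 keto aldehyde (C9 aldehyde on C10, C8 methyl ketone)
Conditions: Dess–Martin periodinane (3 equiv), CH2Cl2, 0 °C → rt
Reagents that add atoms: none
Why: Dess–Martin oxidation takes the primary and the secondary alcohol to aldehyde and ketone in one operation, which removes the C8 epimer mixture, and the aldehyde on quaternary C10 cannot epimerise.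

Step 15
Reactants: 16 keto aldehyde; 17 trimethyl phosphonoacetate
Product: 18 keto enoate (methyl (E)-enoate C12–C11=C9 on C10, C8 methyl ketone, C6 OTBS, C18 OTBDPS)
Conditions: LiCl, DBU, MeCN, 0 °C → rt
Reagents that add atoms: trimethyl phosphonoacetate (17), COC(=O)CP(=O)(OC)OC
Why: Horner–Wadsworth–Emmons olefination under mild LiCl/amine conditions reacts with the aldehyde far faster than with the methyl ketone and gives the (E)-enoate, the weak base sparing the β-silyloxy ketone from elimination.

Step 16
Reactants: 18 keto enoate
Product: 19 ring B hydroxy ester (C8 tertiary alcohol equatorial, C17 methyl axial, CH2CO2Me on C9 equatorial)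
Conditions: SmI2 (0.1 M in THF, 3 equiv), HMPA, t-BuOH (2 equiv), THF, −78 → −20 °C; aq. NH4Cl at −78 °C
Reagents that add atoms: none
Why: Electron transfer from SmI2–HMPA to the C8 methyl ketone gives a samarium ketyl whose carbon adds to C9, the β-carbon of the (E)-enoate on quaternary C10, and a second electron turns the α-ester radical into a samarium enolate that t-BuOH protonates at C11. The closest known reaction type is the SmI2-promoted ketyl–olefin reductive cyclisation of keto enoates to 2-(alkoxycarbonylmethyl)cycloalkanols. Ring B closes 6-exo-trig through a chair on which ring A is trans-fused by the diequatorial C5–C6 and C10–C9 bonds and in which the C6 silyloxy group is equatorial. C9 is controlled by this chair, the enoate arm staying equatorial so that H9 ends axial and anti to the C10 methyl. C8 is controlled by the HMPA-solvated O–Sm group, which avoids the axial position facing the C10 methyl and the enolate being formed, so the hydroxyl ends equatorial and anti to the ester arm with the methyl axial. The step needs cyclisation to win over simple reduction of ketone or enoate and over pinacol coupling, which the proximity of the two termini on ring A and cold, dilute conditions should secure, while a cold quench keeps the trans hydroxy ester from lactonising.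

Step 17
Reactants: 19 ring B hydroxy ester
Product: 20 C8 triethylsilyl ether of 19
Conditions: TESOTf, 2,6-lutidine, CH2Cl2, −78 → 0 °C
Reagents that add atoms: triethylsilyl triflate, CC[Si](CC)(CC)OS(=O)(=O)C(F)(F)F
Why: Silyl triflate silylation caps the tertiary C8 hydroxyl, which would otherwise close onto C12 (as a lactone at the ester stage, as a cyclic ether once C12 carries a leaving group).

Step 18
Reactants: 20 C8 triethylsilyl ether
Product: 21 C12 primary alcohol
Conditions: LiAlH4, THF, 0 °C
Reagents that add atoms: none
Why: LiAlH4 ester reduction gives the C12 primary alcohol, the three silyl ethers being stable to hydride.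

Step 19
Reactants: 21 C12 primary alcohol
Product: 22 C12 primary iodide
Conditions: I2, PPh3, imidazole, CH2Cl2, 0 °C → rt
Reagents that add atoms: iodine, II
Why: Appel-type iodination converts the unhindered primary alcohol into the iodide by SN2 displacement of the oxyphosphonium group.

Step 20
Reactants: 23 chloroprene (2-chlorobuta-1,3-diene)
Product: 24 buta-1,3-dien-2-ylmagnesium chloride
Conditions: Mg turnings, ZnCl2 (cat.), THF, 50 °C
Reagents that add atoms: magnesium, [Mg]
Why: Grignard formation by insertion of magnesium into the vinylic C–Cl bond, known for chloroprene in THF with ZnCl2 as promoter, gives the dienyl nucleophile.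

Step 21
Reactants: 22 C12 primary iodide; 24 buta-1,3-dien-2-ylmagnesium chloride
Product: 25 tris-silylated diene (C6 OTBS, C8 OTES, C18 OTBDPS)
Conditions: Li2CuCl4 (5 mol %), THF, −20 → 0 °C
Reagents that add atoms: buta-1,3-dien-2-ylmagnesium chloride (24), C=CC(=C)[Mg]Cl
Why: Copper-catalysed sp3–sp2 Grignard cross-coupling of a primary alkyl iodide, precedented for this dienyl Grignard reagent, forms C12–C13 and delivers the 2-substituted buta-1,3-diene without touching the silyl ethers.

Step 22
Reactants: 25 tris-silylated diene
Product: 26 6,8-diol with C18 OTBDPS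
Conditions: CSA (0.3 equiv), MeOH/CH2Cl2, 0 °C → rt
Reagents that add atoms: none
Why: Acid-catalysed methanolysis of silyl ethers follows their lability, so the secondary TBS and tertiary TES ethers should be cleaved while the far more acid-stable primary TBDPS ether remains, and the acid is too weak in methanol to protonate the diene.

Step 23
Reactants: 26 6,8-diol
Product: 27 C6 acetate with C18 OTBDPS
Conditions: Ac2O, pyridine, DMAP (cat.), CH2Cl2, 0 °C → rt
Reagents that add atoms: acetic anhydride, CC(=O)OC(C)=O
Why: DMAP-catalysed acylation acetylates the secondary C6 hydroxyl, whereas the tertiary C8 hydroxyl next to the axial methyl does not react at room temperature.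

Step 24
Reactants: 27 C6 acetate
Product: 28 target, CNP0312185.1
Conditions: TBAF, AcOH (1:1), THF, 0 °C → rt
Reagents that add atoms: none
Why: Fluoride-induced desilylation cleaves the Si–O bond of the TBDPS ether, and buffering with acetic acid suppresses base-induced acetyl migration from O6 to the freed C18 hydroxyl.

**Compound list**

1 | dehydroabietic acid | CC(C)C1=CC2=C(C=C1)[C@]3(CCC[C@@]([C@@H]3CC2)(C)C(=O)O)C | starting material
2 | methyl dehydroabietate | CC(C)C1=CC2=C(C=C1)[C@]3(CCC[C@@]([C@@H]3CC2)(C)C(=O)OC)C | intermediate
3 | methyl 7-oxodehydroabietate | CC(C)C1=CC2=C(C=C1)[C@]3(CCC[C@@]([C@@H]3CC2=O)(C)C(=O)OC)C | intermediate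
4 | methyl 7-hydroxydehydroabietate (C7 epimers) | CC(C)C1=CC2=C(C=C1)[C@]3(CCC[C@@]([C@@H]3CC2O)(C)C(=O)OC)C | intermediate
5 | methyl abieta-6,8,11,13-tetraen-18-oate | CC(C)C1=CC2=C(C=C1)[C@]3(CCC[C@@]([C@@H]3C=C2)(C)C(=O)OC)C | intermediate
6 | methyl 6α,7α-epoxyabieta-8,11,13-trien-18-oate (formed in the flask in step 5) | CC(C)C1=CC2=C(C=C1)[C@]3(CCC[C@@]([C@@H]3[C@H]4O[C@H]42)(C)C(=O)OC)C | intermediate
7 | methyl 6-oxoabieta-8,11,13-trien-18-oate | CC(C)C1=CC2=C(C=C1)[C@]3(CCC[C@@]([C@@H]3C(=O)C2)(C)C(=O)OC)C | intermediate
8 | methyl 6β-hydroxyabieta-8,11,13-trien-18-oate | CC(C)C1=CC2=C(C=C1)[C@]3(CCC[C@@]([C@@H]3[C@H](O)C2)(C)C(=O)OC)C | intermediate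
9 | methyl 6β-(tert-butyldimethylsilyloxy)abieta-8,11,13-trien-18-oate | CC(C)C1=CC2=C(C=C1)[C@]3(CCC[C@@]([C@@H]3[C@H](O[Si](C)(C)C(C)(C)C)C2)(C)C(=O)OC)C | intermediate
10 | ring A diacid (C9 methyl ester, C18 and C8 acids, C6 OTBS) | COC(=O)[C@]1(C)CCC[C@](C)(C(=O)O)[C@H]1[C@H](O[Si](C)(C)C(C)(C)C)CC(=O)O | intermediate
11 | Weinreb amide acid (C8 amide, C18 acid) | COC(=O)[C@]1(C)CCC[C@](C)(C(=O)O)[C@H]1[C@H](O[Si](C)(C)C(C)(C)C)CC(=O)N(C)OC | intermediate
12 | keto acid (C8 methyl ketone, C18 acid) | COC(=O)[C@]1(C)CCC[C@](C)(C(=O)O)[C@H]1[C@H](O[Si](C)(C)C(C)(C)C)CC(C)=O | intermediate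
13 | diol ester (C18 CH2OH, C8 carbinol epimers) | COC(=O)[C@]1(C)CCC[C@](C)(CO)[C@H]1[C@H](O[Si](C)(C)C(C)(C)C)CC(C)O | intermediate
14 | C18 TBDPS ether (C8 carbinol epimers) | COC(=O)[C@]1(C)CCC[C@](C)(CO[Si](c2ccccc2)(c2ccccc2)C(C)(C)C)[C@H]1[C@H](O[Si](C)(C)C(C)(C)C)CC(C)O | intermediate
15 | diol (C9 CH2OH, C8 carbinol epimers) | OC[C@]1(C)CCC[C@](C)(CO[Si](c2ccccc2)(c2ccccc2)C(C)(C)C)[C@H]1[C@H](O[Si](C)(C)C(C)(C)C)CC(C)O | intermediate
16 | keto aldehyde | O=C[C@]1(C)CCC[C@](C)(CO[Si](c2ccccc2)(c2ccccc2)C(C)(C)C)[C@H]1[C@H](O[Si](C)(C)C(C)(C)C)CC(C)=O | intermediate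
17 | trimethyl phosphonoacetate | COC(=O)CP(=O)(OC)OC | starting material
18 | keto enoate (precursor of the key step) | COC(=O)/C=C/[C@]1(C)CCC[C@](C)(CO[Si](c2ccccc2)(c2ccccc2)C(C)(C)C)[C@H]1[C@H](O[Si](C)(C)C(C)(C)C)CC(C)=O | intermediate
19 | ring B hydroxy ester (product of the key step) | COC(=O)C[C@H]1[C@]2(C)CCC[C@](C)(CO[Si](c3ccccc3)(c3ccccc3)C(C)(C)C)[C@H]2[C@H](O[Si](C)(C)C(C)(C)C)C[C@]1(C)O | intermediate
20 | C8 triethylsilyl ether of 19 | COC(=O)C[C@H]1[C@]2(C)CCC[C@](C)(CO[Si](c3ccccc3)(c3ccccc3)C(C)(C)C)[C@H]2[C@H](O[Si](C)(C)C(C)(C)C)C[C@]1(C)O[Si](CC)(CC)CC | intermediate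
21 | C12 primary alcohol | OCC[C@H]1[C@]2(C)CCC[C@](C)(CO[Si](c3ccccc3)(c3ccccc3)C(C)(C)C)[C@H]2[C@H](O[Si](C)(C)C(C)(C)C)C[C@]1(C)O[Si](CC)(CC)CC | intermediate
22 | C12 primary iodide | ICC[C@H]1[C@]2(C)CCC[C@](C)(CO[Si](c3ccccc3)(c3ccccc3)C(C)(C)C)[C@H]2[C@H](O[Si](C)(C)C(C)(C)C)C[C@]1(C)O[Si](CC)(CC)CC | intermediate
23 | chloroprene | C=CC(Cl)=C | starting material
24 | buta-1,3-dien-2-ylmagnesium chloride | C=CC(=C)[Mg]Cl | intermediate
25 | tris-silylated diene | C=CC(=C)CC[C@H]1[C@]2(C)CCC[C@](C)(CO[Si](c3ccccc3)(c3ccccc3)C(C)(C)C)[C@H]2[C@H](O[Si](C)(C)C(C)(C)C)C[C@]1(C)O[Si](CC)(CC)CC | intermediate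
26 | 6,8-diol with C18 OTBDPS | C=CC(=C)CC[C@H]1[C@]2(C)CCC[C@](C)(CO[Si](c3ccccc3)(c3ccccc3)C(C)(C)C)[C@H]2[C@H](O)C[C@]1(C)O | intermediate
27 | C6 acetate with C18 OTBDPS | C=CC(=C)CC[C@H]1[C@]2(C)CCC[C@](C)(CO[Si](c3ccccc3)(c3ccccc3)C(C)(C)C)[C@H]2[C@H](OC(C)=O)C[C@]1(C)O | intermediate
28 | CNP0312185.1 | C=CC(=C)CC[C@H]1[C@]2(C)CCC[C@](C)(CO)[C@H]2[C@H](OC(C)=O)C[C@]1(C)O | target

**Count and risks**

Total steps: 24. Longest linear sequence: 23 steps (from 1 through steps 1–19 and 21–24); step 20 is a one-step branch from 23.

Steps most likely to fail: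

Step 8. The risk is competing oxidation at the benzylic C7 methylene and stalling at partly degraded ring C fragments, since the arene carries only alkyl donors. The fallback sets out from 9 and replaces the metal-oxo oxidant by exhaustive ozonolysis (O3, CH2Cl2/AcOH, −20 → 0 °C), which is far less prone to oxidise benzylic C–H bonds. The ozonolysis mixture would be worked up oxidatively in the same flask (30% H2O2, aq. NaOH, then acidification to pH 3) and the route rejoined at 10; new compounds: none F0.

Step 16. The risk is simple reduction of ketone or enoate outrunning C–C bond formation at the hindered β-carbon, or insufficient facial control at C8. The fallback sets out from 18: kinetic deprotonation of the methyl ketone (LiN(i-Pr)2, THF, −78 °C) and trapping with TESCl would give the triethylsilyl enol ether of 18 F1. Iron-hydride hydrogen atom transfer (Fe(acac)3, i.e. iron tris(acetylacetonate), PhSiH3, EtOH/ethylene glycol, 60 °C) would then add hydrogen to the terminal CH2, and the tertiary α-silyloxy radical at C8 would close ring B 6-exo onto the enoate, a known radical conjugate addition of silyl enol ethers. The route is rejoined at 20, and step 17 is then not needed.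

Step 22. The risk is slow methanolysis of the hindered C6 silyl ether, during which the C18 silyl group is lost or the protonated diene is captured by the C8 hydroxyl. The fallback sets out from 25: all three silyl groups would be removed with fluoride (TBAF, THF, 50 °C) to give the 6,8,18-triol F2. Selective silylation of its only primary hydroxyl (TBDPSCl, 1.05 equiv, imidazole, CH2Cl2, 0 °C) would rejoin the route at 26.

Further compounds
F0 | step 8 | none | none
F1 | step 16 | triethylsilyl enol ether of 18 (C8=C17 enol ether) | COC(=O)/C=C/[C@]1(C)CCC[C@](C)(CO[Si](c2ccccc2)(c2ccccc2)C(C)(C)C)[C@H]1[C@H](O[Si](C)(C)C(C)(C)C)CC(=C)O[Si](CC)(CC)CC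
F2 | step 22 | 6,8,18-triol (fully desilylated diene) | C=CC(=C)CC[C@H]1[C@]2(C)CCC[C@](C)(CO)[C@H]2[C@H](O)C[C@]1(C)O
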